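**Retrosynthetic overview**
- C3–O ester bond: core alcohol plus the (Z,Z)-diester acid (made from 3-methylfuran-2(5H)-one and angelic acid); the 9α-OH is put in last by α′-enolate hydroxylation.
- C7=C11: aldol condensation with acetone. C10–H and C3–OH: one dissolving-metal reduction of a bicyclic enedione.
- Ring A: semipinacol 1,2-shift ring expansion of a 1-vinylcyclopentanol, which installs the C4 methyl and the C3 carbonyl in one operation.
- Vinyl carbinol from (S)-Hajos–Parrish ketone and vinylmagnesium bromide; the ketone from 2-methylcyclopentane-1,3-dione and methyl vinyl ketone (proline aldol sets C5).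
- Ring order: cyclopentane (bought) → ring B (Robinson annulation) → ring A (expansion of the five-membered ring).

Assumption: eremophilane numbering is used (C3 ester carbon, C4 CHMe, C5 quaternary C–Me, C7 isopropylidene carbon, C8 C=O, C9 CHOH, C10 ring-fusion CH); the SMILES is read as (3R,4R,5R,9S,10R), i.e. trans-fused, 3α-acyloxy, 4β,5β-dimethyl, 9α-OH, both side-chain alkenes Z.

**Step 1**
Reactants: 1 2-methylcyclopentane-1,3-dione; 2 but-3-en-2-one (methyl vinyl ketone)
Product: 3 2-methyl-2-(3-oxobutyl)cyclopentane-1,3-dione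
Conditions: H2O, AcOH (cat.), 70 °C
Reagents that add atoms: none
Why: Michael addition of the acidic cyclic 1,3-dione to the enone in water; no stereocentre is formed.

**Step 2**
Reactants: 3 2-methyl-2-(3-oxobutyl)cyclopentane-1,3-dione
Product: 5 (S)-Hajos–Parrish ketone [(7aS)-7a-methyl-2,3,7,7a-tetrahydro-1H-indene-1,5(6H)-dione], via Hajos ketol 4 (not isolated)
Conditions: (S)-proline (3 mol %), DMF, 16 °C, 24 h; then H2SO4 (cat.), 95 °C; recrystallise
Reagents that add atoms: none
Why: The proline enamine intramolecular aldol reaction (Hajos–Parrish–Eder–Sauer–Wiechert) desymmetrises the dione and sets the quaternary centre as S (the future C5), acid dehydration gives the enone, and recrystallisation raises the ee above 99%.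

**Step 3**
Reactants: 5 (S)-Hajos–Parrish ketone; 6 vinylmagnesium bromide
Product: 7 (1R,7aS)-1-ethenyl-1-hydroxy-7a-methyl-1,2,3,6,7,7a-hexahydro-5H-inden-5-one (1β-OH and 1α-vinyl)
Conditions: CH2=CHMgBr (1.2 equiv), LaCl3·2LiCl (1.0 equiv), THF, −78 °C; aq. NH4Cl
Reagents that add atoms: none
Why: 1,2-Grignard addition to the more electrophilic saturated cyclopentanone (the conjugated carbonyl is less reactive and LaCl3·2LiCl suppresses enolisation) from the face opposite the angular methyl, as in additions to 17-keto steroids.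

**Step 4**
Reactants: 7 (1R,7aS)-1-ethenyl-1-hydroxy-7a-methyl-1,2,3,6,7,7a-hexahydro-5H-inden-5-one
Product: 8 (4aR,5R)-4a,5-dimethyl-4,4a,7,8-tetrahydronaphthalene-2,6(3H,5H)-dione
Conditions: divalent cobalt salen complex C36H52CoN2O2 [N,N′-bis(3,5-di-tert-butylsalicylidene)-(R,R)-cyclohexane-1,2-diaminatocobalt] (5 mol %), N-fluoro-2,4,6-trimethylpyridinium tetrafluoroborate (1.2 equiv), PhSiH3 (1.2 equiv), CH2Cl2/(CF3)2CHOH 9:1, 0 °C to rt
Reagents that add atoms: none
Why: Proposed new method: a trivalent cobalt hydride (from the cobalt complex, the N-fluoropyridinium oxidant and PhSiH3) transfers a hydrogen atom to the terminal vinyl carbon, the secondary radical is captured and oxidised to a tetravalent alkylcobalt species, and the antiperiplanar C1–C7a bond (the quaternary, more electron-rich ring carbon) shifts to that carbon with loss of divalent cobalt while the carbinol becomes the ketone, so one 1,2-shift ring expansion builds ring A, places the C4 methyl and moves the carbonyl to C3; the methyl is set cis to the angular methyl because in the reactive rotamer it lies on the hydroxyl side and not under the five-membered ring; the closest known reaction type is the cobalt-hydride hydrogen-atom-transfer/radical–polar crossover semipinacol rearrangement of tertiary allylic alcohols carrying 1,1-disubstituted alkenes, which has not been shown for an unsubstituted vinyl group on an unstrained cyclopentanol with migration of a quaternary carbon.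

**Step 5**
Reactants: 8 (4aR,5R)-4a,5-dimethyl-4,4a,7,8-tetrahydronaphthalene-2,6(3H,5H)-dione
Product: 9 (4aS,5R,6R,8aS)-6-hydroxy-4a,5-dimethyloctahydronaphthalen-2(1H)-one (trans-fused; 3α-OH 4β-Me 5β-Me 10α-H)
Conditions: Li (6 equiv), NH3/THF, t-BuOH (3 equiv), −78 °C; solid NH4Cl
Reagents that add atoms: none
Why: Dissolving-metal (Birch-type) reduction: the enone gives the trans-fused ring junction by protonation of the β-carbanion anti to the angular methyl (10α-H) and survives as its enolate, while the saturated ketone is reduced under thermodynamic control to the equatorial 3α-alcohol.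

**Step 6**
Reactants: 9 (4aS,5R,6R,8aS)-6-hydroxy-4a,5-dimethyloctahydronaphthalen-2(1H)-one; 10 acetone
Product: 11 (3S,4aS,5R,6R,8aS)-6-hydroxy-3-(2-hydroxypropan-2-yl)-4a,5-dimethyloctahydronaphthalen-2(1H)-one (C3 epimers tolerated)
Conditions: LiN(iPr)2 (2.3 equiv), THF, −78 °C; ZnCl2 (1.2 equiv); acetone (5 equiv), −78 to −40 °C; AcOH
Reagents that add atoms: none
Why: Directed aldol addition: the kinetic enolate of the trans-fused ketone forms at C7, away from the ring fusion (as C2 in 3-keto-5α-steroids), and its zinc enolate adds to acetone; the new centre is erased in the next step.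

**Step 7**
Reactants: 11 (3S,4aS,5R,6R,8aS)-6-hydroxy-3-(2-hydroxypropan-2-yl)-4a,5-dimethyloctahydronaphthalen-2(1H)-one
Product: 12 (4aS,5R,6R,8aS)-6-hydroxy-4a,5-dimethyl-3-(propan-2-ylidene)octahydronaphthalen-2(1H)-one
Conditions: TsOH·H2O (10 mol %), benzene, reflux (Dean–Stark)
Reagents that add atoms: none
Why: Acid-catalysed dehydration of the tertiary β-hydroxy ketone to the conjugated tetrasubstituted isopropylidene ketone; the secondary equatorial alcohol does not eliminate under these conditions.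

**Step 8**
Reactants: 13 3-methylfuran-2(5H)-one
Product: 15 4-methoxybenzyl (Z)-4-hydroxy-2-methylbut-2-enoate, via potassium (Z)-4-hydroxy-2-methylbut-2-enoate 14 (not isolated)
Conditions: KOH (1.0 equiv), MeOH/H2O, 0 °C to rt; evaporate; 4-MeOC6H4CH2Cl, Bu4NI (cat.), DMF, rt; used at once
Reagents that add atoms: potassium hydroxide [K+].[OH-]; 4-methoxybenzyl chloride COc1ccc(CCl)cc1
Why: Saponification opens the butenolide to the Z-hydroxy carboxylate (geometry fixed by the ring) and SN2 O-alkylation of the carboxylate gives the PMB ester, which blocks the acid during the next step.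

**Step 9**
Reactants: 15 4-methoxybenzyl (Z)-4-hydroxy-2-methylbut-2-enoate; 16 angelic acid [(Z)-2-methylbut-2-enoic acid]
Product: 17 4-methoxybenzyl (Z)-2-methyl-4-{[(Z)-2-methylbut-2-enoyl]oxy}but-2-enoate
Conditions: PPh3, diisopropyl azodicarboxylate (DIAD), THF, −20 to 0 °C
Reagents that add atoms: none
Why: Mitsunobu esterification: angelic acid acts as the carboxylate nucleophile at the activated primary allylic carbon, so no acyl activation occurs and the Z geometry of the angelate is not scrambled.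

**Step 10**
Reactants: 17 4-methoxybenzyl (Z)-2-methyl-4-{[(Z)-2-methylbut-2-enoyl]oxy}but-2-enoate
Product: 18 (Z)-2-methyl-4-{[(Z)-2-methylbut-2-enoyl]oxy}but-2-enoic acid
Conditions: CF3CO2H, anisole, CH2Cl2, 0 °C
Reagents that add atoms: none
Why: Acidolysis of the PMB ester with anisole trapping the benzylic cation; the allylic angelate and both Z-alkenes are stable to cold trifluoroacetic acid.

**Step 11**
Reactants: 12 (4aS,5R,6R,8aS)-6-hydroxy-4a,5-dimethyl-3-(propan-2-ylidene)octahydronaphthalen-2(1H)-one; 18 (Z)-2-methyl-4-{[(Z)-2-methylbut-2-enoyl]oxy}but-2-enoic acid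
Product: 20 (1R,2R,4aS,8aS)-1,8a-dimethyl-6-oxo-7-(propan-2-ylidene)decahydronaphthalen-2-yl (Z)-2-methyl-4-{[(Z)-2-methylbut-2-enoyl]oxy}but-2-enoate, via Yamaguchi mixed anhydride 19 (not isolated)
Conditions: 2,4,6-Cl3C6H2COCl, Et3N, toluene, rt; then 12, DMAP (0.3 equiv), rt
Reagents that add atoms: 2,4,6-trichlorobenzoyl chloride O=C(Cl)c1c(Cl)cc(Cl)cc1Cl (its atoms stay in 19 only)
Why: Yamaguchi esterification through the mixed anhydride acylates the only hydroxyl (equatorial 3α-OH) with retention at C3; room temperature and sub-stoichiometric DMAP limit Z-to-E isomerisation.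

**Step 12**
Reactants: 20 (1R,2R,4aS,8aS)-1,8a-dimethyl-6-oxo-7-(propan-2-ylidene)decahydronaphthalen-2-yl (Z)-2-methyl-4-{[(Z)-2-methylbut-2-enoyl]oxy}but-2-enoate
Product: 21 (1R,2R,4aR,5S,8aR)-5-hydroxy-1,8a-dimethyl-6-oxo-7-(propan-2-ylidene)decahydronaphthalen-2-yl (Z)-2-methyl-4-{[(Z)-2-methylbut-2-enoyl]oxy}but-2-enoate (CNP0308665.1)
Conditions: KN(SiMe3)2 (1.1 equiv), THF, −78 °C; 2-(benzenesulfonyl)-3-phenyloxaziridine (1.5 equiv), −78 °C; AcOH
Reagents that add atoms: 2-(benzenesulfonyl)-3-phenyloxaziridine O=S(=O)(N1OC1c1ccccc1)c1ccccc1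
Why: Kinetic α′-deprotonation of the cross-conjugated ketone at C9 (far more acidic than the ester γ-positions) and Davis oxaziridine hydroxylation of the potassium enolate from the α face, opposite the axial angular methyl, gives the equatorial 9α-alcohol, which is also the more stable epimer.

**Compound list**
1 | 2-methylcyclopentane-1,3-dione | CC1C(=O)CCC1=O | starting material
2 | but-3-en-2-one (methyl vinyl ketone) | CC(=O)C=C | starting material
3 | 2-methyl-2-(3-oxobutyl)cyclopentane-1,3-dione | CC(=O)CCC1(C)C(=O)CCC1=O | intermediate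
4 | Hajos ketol, (3aS,7aS)-3a-hydroxy-7a-methylhexahydro-1H-indene-1,5(4H)-dione | C[C@]12CCC(=O)C[C@@]1(O)CCC2=O | intermediate
5 | (S)-Hajos–Parrish ketone, (7aS)-7a-methyl-2,3,7,7a-tetrahydro-1H-indene-1,5(6H)-dione | C[C@]12CCC(=O)C=C1CCC2=O | intermediate
6 | vinylmagnesium bromide | C=C[Mg]Br | starting material
7 | (1R,7aS)-1-ethenyl-1-hydroxy-7a-methyl-1,2,3,6,7,7a-hexahydro-5H-inden-5-one | C=C[C@]1(O)CCC2=CC(=O)CC[C@]12C | intermediate
8 | (4aR,5R)-4a,5-dimethyl-4,4a,7,8-tetrahydronaphthalene-2,6(3H,5H)-dione | O=C1CCC2=CC(=O)CC[C@]2(C)[C@H]1C | intermediate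
9 | (4aS,5R,6R,8aS)-6-hydroxy-4a,5-dimethyloctahydronaphthalen-2(1H)-one | O[C@@H]1CC[C@H]2CC(=O)CC[C@]2(C)[C@H]1C | intermediate
10 | acetone | CC(C)=O | starting material
11 | (3S,4aS,5R,6R,8aS)-6-hydroxy-3-(2-hydroxypropan-2-yl)-4a,5-dimethyloctahydronaphthalen-2(1H)-one | O[C@@H]1CC[C@H]2CC(=O)[C@H](C(C)(C)O)C[C@]2(C)[C@H]1C | intermediate
12 | (4aS,5R,6R,8aS)-6-hydroxy-4a,5-dimethyl-3-(propan-2-ylidene)octahydronaphthalen-2(1H)-one | O[C@@H]1CC[C@H]2CC(=O)C(=C(C)C)C[C@]2(C)[C@H]1C | intermediate
13 | 3-methylfuran-2(5H)-one | CC1=CCOC1=O | starting material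
14 | potassium (Z)-4-hydroxy-2-methylbut-2-enoate | [K+].OC/C=C(/C)C(=O)[O-] | intermediate
15 | 4-methoxybenzyl (Z)-4-hydroxy-2-methylbut-2-enoate | OC/C=C(/C)C(=O)OCc1ccc(OC)cc1 | intermediate
16 | angelic acid, (Z)-2-methylbut-2-enoic acid | C/C=C(/C)C(=O)O | starting material
17 | 4-methoxybenzyl (Z)-2-methyl-4-{[(Z)-2-methylbut-2-enoyl]oxy}but-2-enoate | C/C=C(/C)C(=O)OC/C=C(/C)C(=O)OCc1ccc(OC)cc1 | intermediate
18 | (Z)-2-methyl-4-{[(Z)-2-methylbut-2-enoyl]oxy}but-2-enoic acid | C/C=C(/C)C(=O)OC/C=C(/C)C(=O)O | intermediate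
19 | mixed anhydride of 18 with 2,4,6-trichlorobenzoic acid | C/C=C(/C)C(=O)OC/C=C(/C)C(=O)OC(=O)c1c(Cl)cc(Cl)cc1Cl | intermediate
20 | (1R,2R,4aS,8aS)-1,8a-dimethyl-6-oxo-7-(propan-2-ylidene)decahydronaphthalen-2-yl (Z)-2-methyl-4-{[(Z)-2-methylbut-2-enoyl]oxy}but-2-enoate | C/C=C(/C)C(=O)OC/C=C(/C)C(=O)O[C@@H]1CC[C@H]2CC(=O)C(=C(C)C)C[C@]2(C)[C@H]1C | intermediate
21 | (1R,2R,4aR,5S,8aR)-5-hydroxy-1,8a-dimethyl-6-oxo-7-(propan-2-ylidene)decahydronaphthalen-2-yl (Z)-2-methyl-4-{[(Z)-2-methylbut-2-enoyl]oxy}but-2-enoate | C/C=C(/C)C(=O)OC/C=C(/C)C(=O)O[C@@H]1CC[C@H]2[C@H](O)C(=O)C(=C(C)C)C[C@]2(C)[C@H]1C | target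

**Step count**
Total: 12 steps. Longest linear sequence: 9 steps (steps 1–7, 11, 12); the acid 18 is made in a 3-step side branch (steps 8–10).

**Three steps most likely to fail**

Step 4 (the proposed new ring expansion). Failure modes: closure of the carbinol oxygen onto the alkylcobalt carbon to give a spiro-epoxide, migration of the CH2 instead of the quaternary carbon, reduction of the enone, or a poor cis/trans ratio at C4. The fallback uses known chemistry, sets out from 5 and returns at 8. 1-Lithio-1-(methylselanyl)ethane (from 1,1-bis(methylselanyl)ethane and n-BuLi, THF, −78 °C) is added to the saturated ketone of 5 to give the β-hydroxy selenide (7aS)-1-hydroxy-7a-methyl-1-[1-(methylselanyl)ethyl]-1,2,3,6,7,7a-hexahydro-5H-inden-5-one F1. AgBF4 in CH2Cl2 then triggers the Krief-type ring enlargement of the β-hydroxyalkyl selenide, in which the more substituted carbon migrates, to give 8. The C4 epimers are separated and the unwanted one is recycled by base equilibration.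

Step 11 (esterification with the Z,Z-acid). Failure modes: Z-to-E isomerisation of the activated α-methyl enoate, or slow acylation next to the C4 methyl. The fallback sets out from 12 and returns at 20, and forms the ester by carboxylate SN2 instead of acyl transfer. Dess–Martin periodinane oxidises 12 to the diketone (4aS,5R,8aS)-4a,5-dimethyl-3-(propan-2-ylidene)octahydronaphthalene-2,6-dione F2. LiBH(s-Bu)3 at −78 °C then reduces the saturated ketone from the equatorial side (axial attack is blocked by the syn-axial angular methyl) to the axial alcohol (4aS,5R,6S,8aS)-6-hydroxy-4a,5-dimethyl-3-(propan-2-ylidene)octahydronaphthalen-2(1H)-one F3. A Mitsunobu reaction of F3 with 18 (PPh3, DIAD) inverts C3 and gives 20 without activating the acid.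

Step 12 (late α′-hydroxylation beside two unsaturated esters). Failure modes: γ-deprotonation of the esters or of the isopropylidene methyls, or slow removal of the hindered C9 proton. The fallback sets out from 12 and returns at 21, and hydroxylates before the ester is present:
- Et3SiCl/imidazole converts 12 into the triethylsilyl ether (4aS,5R,6R,8aS)-4a,5-dimethyl-3-(propan-2-ylidene)-6-(triethylsilyloxy)octahydronaphthalen-2(1H)-one F4.
- KN(SiMe3)2 and the Davis oxaziridine give the 9α-alcohol (1S,4aR,5R,6R,8aR)-1-hydroxy-4a,5-dimethyl-3-(propan-2-ylidene)-6-(triethylsilyloxy)octahydronaphthalen-2(1H)-one F5.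
- t-BuMe2SiOTf/2,6-lutidine gives the bis-silyl ether, the 1-(tert-butyldimethylsilyloxy) derivative of F5, F6.
- PPTS in MeOH removes only the triethylsilyl group to give (1S,4aR,5R,6R,8aR)-1-(tert-butyldimethylsilyloxy)-6-hydroxy-4a,5-dimethyl-3-(propan-2-ylidene)octahydronaphthalen-2(1H)-one F7.
- Yamaguchi esterification with 18 gives the 9-O-tert-butyldimethylsilyl ether of 21, F8.
- HF·pyridine gives 21.

**Further compounds**
F1 | step 4 | (7aS)-1-hydroxy-7a-methyl-1-[1-(methylselanyl)ethyl]-1,2,3,6,7,7a-hexahydro-5H-inden-5-one | C[Se]C(C)[C@]1(O)CCC2=CC(=O)CC[C@]12C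
F2 | step 11 | (4aS,5R,8aS)-4a,5-dimethyl-3-(propan-2-ylidene)octahydronaphthalene-2,6-dione | O=C1CC[C@H]2CC(=O)C(=C(C)C)C[C@]2(C)[C@H]1C
F3 | step 11 | (4aS,5R,6S,8aS)-6-hydroxy-4a,5-dimethyl-3-(propan-2-ylidene)octahydronaphthalen-2(1H)-one | O[C@H]1CC[C@H]2CC(=O)C(=C(C)C)C[C@]2(C)[C@H]1C
F4 | step 12 | (4aS,5R,6R,8aS)-4a,5-dimethyl-3-(propan-2-ylidene)-6-(triethylsilyloxy)octahydronaphthalen-2(1H)-one | CC[Si](CC)(CC)O[C@@H]1CC[C@H]2CC(=O)C(=C(C)C)C[C@]2(C)[C@H]1C
F5 | step 12 | (1S,4aR,5R,6R,8aR)-1-hydroxy-4a,5-dimethyl-3-(propan-2-ylidene)-6-(triethylsilyloxy)octahydronaphthalen-2(1H)-one | CC[Si](CC)(CC)O[C@@H]1CC[C@H]2[C@H](O)C(=O)C(=C(C)C)C[C@]2(C)[C@H]1C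
F6 | step 12 | (1S,4aR,5R,6R,8aR)-1-(tert-butyldimethylsilyloxy)-4a,5-dimethyl-3-(propan-2-ylidene)-6-(triethylsilyloxy)octahydronaphthalen-2(1H)-one | CC[Si](CC)(CC)O[C@@H]1CC[C@H]2[C@H](O[Si](C)(C)C(C)(C)C)C(=O)C(=C(C)C)C[C@]2(C)[C@H]1C
F7 | step 12 | (1S,4aR,5R,6R,8aR)-1-(tert-butyldimethylsilyloxy)-6-hydroxy-4a,5-dimethyl-3-(propan-2-ylidene)octahydronaphthalen-2(1H)-one | O[C@@H]1CC[C@H]2[C@H](O[Si](C)(C)C(C)(C)C)C(=O)C(=C(C)C)C[C@]2(C)[C@H]1C
F8 | step 12 | 9-O-tert-butyldimethylsilyl ether of 21 | C/C=C(/C)C(=O)OC/C=C(/C)C(=O)O[C@@H]1CC[C@H]2[C@H](O[Si](C)(C)C(C)(C)C)C(=O)C(=C(C)C)C[C@]2(C)[C@H]1C
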